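**Retrosynthetic overview**
1. Target 28 ← double chlorination of the chlorine-free macrolide 26 ← acylketene macrolactonisation of seco ester 24 ← acylation of an acetoacetate dianion by Weinreb amide 21.
2. (Z,Z)-Dienol 21 ← sila-Sonogashira coupling of silylalkyne 16 with (S,Z)-iodoalkenol 19, then Zn(Cu/Ag) semireduction.
3. Decalin 16 ← trans-enone 9 by stereospecific anti-SE2' propargylation at C2 with the axially chiral allenylstannane 12, then ketone → alkene through the enol triflate.
4. Enone 9 ← cis-adduct 4 (C1 ketone → C1–C9 Weinreb amide, ketal hydrolysis, C4a epimerisation) ← enantioselective Diels–Alder reaction that breaks the symmetry of dienone 2, the dearomatised form of 4-methoxyphenol.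
5. Ring order: ring B (from the arene), then ring A (Diels–Alder), then the 14-membered lactone last.

Convention: decalin atoms carry naphthalene numbers (C1 bears the acyl chain, C2 the dienyl chain, C8 the secondary methyl); β is the face of the C8 methyl.
Assumption: (R)-BINOL/TiCl2(O-iPr)2 gives adduct 4 in the sense drawn (otherwise the (S)-ligand is used); 1,3-dicarbonyl compounds are drawn as keto forms and 24–27 are mixtures of epimers at the α-methyl carbon.

**Route**

Step 1
Reactants: 1 4-methoxyphenol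
Product: 2 4,4-dimethoxycyclohexa-2,5-dien-1-one
Conditions: PhI(OAc)2, MeOH, 0 °C to rt
Reagents that add atoms: methanol, CO
Why: hypervalent-iodine oxidative dearomatisation of a para-alkoxyphenol with methanol capture (quinone monoketal formation) gives a flat achiral dienone whose two enone halves are homotopic.

Step 2
Reactants: 2 4,4-dimethoxycyclohexa-2,5-dien-1-one; 3 (E)-2-methylpenta-1,3-diene
Product: 4 cis-fused 4,4-dimethoxy-6,8-dimethyl-4a,5,8,8a-tetrahydronaphthalen-1(4H)-one (4a-H, 8a-H and 8-H all α; 8-Me β)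
Conditions: (R)-BINOL (20 mol %), TiCl2(O-iPr)2 (20 mol %), 4 Å MS, CH2Cl2, −20 °C to rt, 3 equiv of 3
Reagents that add atoms: none
Why: key step, a catalytic enantioselective Diels–Alder reaction that breaks the symmetry of 2: the ketone is the only activating group, so the unsubstituted diene terminus bonds to its β-carbon (ortho/para rule) and the carbonyl lies endo (8-Me cis to C1, cis fusion), while the chiral titanium Lewis acid selects one enantiotopic enone face and fixes C8 and C8a absolutely (C4a is inverted in step 5).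

Step 3
Reactants: 4 cis-fused dimethoxy enone
Product: 6 cis-fused 4,4-dimethoxy-6,8-dimethyl-3,4,4a,5,8,8a-hexahydronaphthalen-1-yl trifluoromethanesulfonate, via lithium enolate 5 (not isolated)
Conditions: LiBH(s-Bu)3, THF, −78 °C; then PhNTf2, −78 to 0 °C
Reagents that add atoms: N-phenylbis(trifluoromethanesulfonimide), O=S(=O)(N(c1ccccc1)S(=O)(=O)C(F)(F)F)C(F)(F)F
Why: 1,4-hydride addition to the β-unsubstituted enone gives the C1–C2 enolate regiospecifically and O-triflation traps it (reductive enol triflate formation); C8a is not touched.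

Step 4
Reactants: 6 enol triflate
Product: 7 cis-fused 4,4-dimethoxy-N-methoxy-N,6,8-trimethyl-3,4,4a,5,8,8a-hexahydronaphthalene-1-carboxamide
Conditions: Pd(OAc)2 (5 mol %), Xantphos (6 mol %), CO (1 atm), MeNHOMe·HCl, Et3N, DMF, 60 °C
Reagents that add atoms: carbon monoxide, [C-]#[O+]; N,O-dimethylhydroxylamine hydrochloride, CNOC.Cl
Why: palladium-catalysed aminocarbonylation of the enol triflate turns the C1 carbonyl of the cycloadduct into the C1–C9 bond at the acid oxidation level (Weinreb amide).

Step 5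
Reactants: 7 ketal enamide
Product: 9 trans-fused N-methoxy-N,6,8-trimethyl-4-oxo-1,4,4a,5,8,8a-hexahydronaphthalene-1-carboxamide (1-H β, 4a-H β, 8a-H α, 8-Me β), via cis-fused keto amide 8 (not isolated)
Conditions: 2 M aq. HCl, THF, 50 °C
Reagents that add atoms: water, O
Why: ketal hydrolysis frees the C4 ketone, the C1=C2 bond moves into conjugation with it through the dienol (γ-protonation puts H on C1 with the amide equatorial) and C4a equilibrates through the C4 enol to the trans-fused isomer with the 8-methyl pseudoaxial as in the target (acid-catalysed enolisation under thermodynamic control; recovered cis isomer is re-equilibrated).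

Step 6
Reactants: 10 4-(trimethylsilyl)but-3-yn-2-ol
Product: 11 4-(trimethylsilyl)but-3-yn-2-yl methanesulfonate
Conditions: MsCl, Et3N, CH2Cl2, −78 °C
Reagents that add atoms: methanesulfonyl chloride, CS(=O)(=O)Cl
Why: O-sulfonylation with retention activates the propargylic position.

Step 7
Reactants: 11 propargylic mesylate
Product: 12 tributyl[1-(trimethylsilyl)buta-1,2-dien-1-yl]stannane
Conditions: Bu3SnH, LiN(i-Pr)2, THF, 0 °C; CuBr·SMe2, −78 °C; then 11
Reagents that add atoms: tributylstannyllithium, [Li][Sn](CCCC)(CCCC)CCCC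
Why: anti-SN2' displacement of the propargylic mesylate by the stannylcopper reagent transfers the central chirality of the mesylate to the allene axis.

Step 8
Reactants: 9 trans-enone amide; 12 allenylstannane, the enantiomer that delivers the (2S) side chain of 13 being chosen by trial
Product: 13 trans-fused N-methoxy-N,6,8-trimethyl-4-oxo-2-[(2S)-4-(trimethylsilyl)but-3-yn-2-yl]-1,2,3,4,4a,5,8,8a-octahydronaphthalene-1-carboxamide (C2 chain α and axial, cis to the C1 amide)
Conditions: TiCl4 (1.1 equiv, precomplexed with 9), CH2Cl2, −78 °C; then 12; aq. NaHCO3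
Reagents that add atoms: none
Why: Proposed new method: the TiCl4-activated enone is attacked at C2 along the axial trajectory of the rigid trans-fused ring (α face, anti to axial H-1), and the allene reacts through its CH(Me) terminus anti to the C–Sn bond (β-stannyl-stabilised vinyl cation, loss of Bu3Sn+), so both enone face and allene face are fixed and C2 and the side-chain methyl carbon form as single isomers; the closest known reactions are the TiCl4-promoted conjugate propargylation of enones by allenylstannanes and the anti-SE2' additions of chiral allenylstannanes to aldehydes.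

Step 9
Reactants: 13 keto amide
Product: 15 trans-fused 1-[methoxy(methyl)carbamoyl]-6,8-dimethyl-2-[(2S)-4-(trimethylsilyl)but-3-yn-2-yl]-1,2,4a,5,8,8a-hexahydronaphthalen-4-yl trifluoromethanesulfonate, via potassium enolate 14 (not isolated)
Conditions: KN(SiMe3)2 (1.05 equiv), THF, −78 °C; then PhNTf2
Reagents that add atoms: N-phenylbis(trifluoromethanesulfonimide), O=S(=O)(N(c1ccccc1)S(=O)(=O)C(F)(F)F)C(F)(F)F
Why: kinetic deprotonation of the ketone at the C3 methylene (away from the ring fusion, faster than the hindered amide α-CH) and O-triflation place the future C3=C4 double bond.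

Step 10
Reactants: 15 enol triflate
Product: 16 trans-fused N-methoxy-N,6,8-trimethyl-2-[(2S)-4-(trimethylsilyl)but-3-yn-2-yl]-1,2,4a,5,8,8a-hexahydronaphthalene-1-carboxamide
Conditions: Pd(OAc)2 (5 mol %), PPh3 (10 mol %), HCO2H, n-Bu3N, DMF, 60 °C
Reagents that add atoms: none
Why: palladium-catalysed formate reduction of the enol triflate gives the C3=C4 alkene without touching the silyl-capped alkyne, the Weinreb amide or the ring A alkene.

Step 11
Reactants: 17 (S)-but-3-yn-2-ol
Product: 18 (S)-4-iodobut-3-yn-2-ol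
Conditions: N-iodosuccinimide, AgNO3 (10 mol %), acetone, rt
Reagents that add atoms: N-iodosuccinimide, O=C1CCC(=O)N1I
Why: silver-catalysed electrophilic iodination of the terminal alkyne; the carbinol centre comes from the chiral pool and is untouched.

Step 12
Reactants: 18 iodoalkyne
Product: 19 (S,Z)-4-iodobut-3-en-2-ol
Conditions: 2-nitrobenzenesulfonyl hydrazide, Et3N, THF/i-PrOH, rt
Reagents that add atoms: none
Why: syn addition of diimide to the iodoalkyne gives the (Z)-vinyl iodide without C–I cleavage.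

Step 13
Reactants: 16 silylalkyne amide; 19 (S,Z)-4-iodobut-3-en-2-ol
Product: 20 trans-fused 2-[(2S,5Z,7S)-7-hydroxyoct-5-en-3-yn-2-yl]-N-methoxy-N,6,8-trimethyl-1,2,4a,5,8,8a-hexahydronaphthalene-1-carboxamide
Conditions: Pd(PPh3)4 (5 mol %), CuI (10 mol %), CsF, Et3N, DMF, 40 °C
Reagents that add atoms: none
Why: fluoride-promoted sila-Sonogashira coupling (silicon-to-copper transfer of the alkynyl group, then palladium-catalysed coupling) joins the fragments with retention of the (Z) geometry of the vinyl iodide.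

Step 14
Reactants: 20 enyne alcohol
Product: 21 trans-fused 2-[(2R,3Z,5Z,7S)-7-hydroxyocta-3,5-dien-2-yl]-N-methoxy-N,6,8-trimethyl-1,2,4a,5,8,8a-hexahydronaphthalene-1-carboxamide
Conditions: Zn dust activated with Cu(OAc)2 and AgNO3, MeOH/H2O (1:1), 40 °C
Reagents that add atoms: none
Why: activated-zinc (Boland) semireduction of the conjugated enyne is cis-specific and stops at the (Z,Z)-diene, leaving isolated alkenes and the amide alone.

Step 15
Reactants: 21 dienol amide; 22 tert-butyl 2-methyl-3-oxobutanoate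
Product: 24 tert-butyl 5-{trans-fused 2-[(2R,3Z,5Z,7S)-7-hydroxyocta-3,5-dien-2-yl]-6,8-dimethyl-1,2,4a,5,8,8a-hexahydronaphthalen-1-yl}-2-methyl-3,5-dioxopentanoate, via acetoacetate dianion 23 (not isolated)
Conditions: 22 (4 equiv), NaH, THF, 0 °C; n-BuLi, 0 °C; then 21, −78 to 0 °C; aq. NH4Cl
Reagents that add atoms: none
Why: the γ-carbanion of the β-keto ester dianion (Huckin–Weiler) acylates at the Weinreb amide, whose chelated tetrahedral adduct prevents over-addition, building the 3,5-diketo ester; one equivalent of dianion is spent on the free hydroxyl, and C1 (now α to a ketone) stays in its equatorial, thermodynamic configuration.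

Step 16
Reactants: 24 seco tert-butyl ester
Product: 26 14-membered macrolide lacking both chlorines (target skeleton with CH2 between the two ketones), via acylketene 25 (not isolated)
Conditions: toluene, 110 °C, 0.5 mM, slow addition
Reagents that add atoms: none
Why: thermal loss of tert-butanol from the β-keto ester gives an acylketene that is captured by the secondary alcohol held nearby by the cis C1/C2 substitution and the (Z,Z)-diene (acylketene macrolactonisation); the lactone carbinol keeps its (S) configuration.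

Step 17
Reactants: 26 chlorine-free macrolide
Product: 28 chlorotonil A (target), via monochloride 27 (not isolated)
Conditions: N-chlorosuccinimide (2.1 equiv), 2,6-lutidine (0.2 equiv), CH2Cl2, 0 °C to rt
Reagents that add atoms: N-chlorosuccinimide, O=C1CCC(=O)N1Cl
Why: electrophilic chlorination occurs twice at the most enolised position, the CH2 between the two ketones, and the acidic α-methyl centre between ketone and lactone equilibrates under the mild base to the macrocycle-preferred (S) configuration of the natural product.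

**Compound list**
1 | 4-methoxyphenol | COc1ccc(O)cc1 | starting material
2 | 4,4-dimethoxycyclohexa-2,5-dien-1-one | COC1(OC)C=CC(=O)C=C1 | intermediate
3 | (E)-2-methylpenta-1,3-diene | C=C(C)/C=C/C | starting material
4 | cis-fused 4,4-dimethoxy-6,8-dimethyl-4a,5,8,8a-tetrahydronaphthalen-1(4H)-one | CC1=C[C@@H](C)[C@H]2C(=O)C=CC(OC)(OC)[C@H]2C1 | intermediate
5 | lithium enolate of the 2,3-dihydro ketone | CC1=C[C@@H](C)[C@H]2C([O-])=CCC(OC)(OC)[C@H]2C1.[Li+] | intermediate
6 | cis-fused 4,4-dimethoxy-6,8-dimethyl-3,4,4a,5,8,8a-hexahydronaphthalen-1-yl triflate | CC1=C[C@@H](C)[C@H]2C(OS(=O)(=O)C(F)(F)F)=CCC(OC)(OC)[C@H]2C1 | intermediate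
7 | cis-fused 4,4-dimethoxy-N-methoxy-N,6,8-trimethyl-3,4,4a,5,8,8a-hexahydronaphthalene-1-carboxamide | CC1=C[C@@H](C)[C@H]2C(C(=O)N(C)OC)=CCC(OC)(OC)[C@H]2C1 | intermediate
8 | cis-fused N-methoxy-N,6,8-trimethyl-4-oxo-3,4,4a,5,8,8a-hexahydronaphthalene-1-carboxamide | CC1=C[C@@H](C)[C@H]2C(C(=O)N(C)OC)=CCC(=O)[C@H]2C1 | intermediate
9 | trans-fused N-methoxy-N,6,8-trimethyl-4-oxo-1,4,4a,5,8,8a-hexahydronaphthalene-1-carboxamide | CC1=C[C@@H](C)[C@H]2[C@H](C(=O)N(C)OC)C=CC(=O)[C@@H]2C1 | intermediate
10 | 4-(trimethylsilyl)but-3-yn-2-ol (10–12 are single enantiomers, drawn without stereodescriptors) | CC(O)C#C[Si](C)(C)C | starting material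
11 | 4-(trimethylsilyl)but-3-yn-2-yl methanesulfonate | CC(OS(C)(=O)=O)C#C[Si](C)(C)C | intermediate
12 | tributyl[1-(trimethylsilyl)buta-1,2-dien-1-yl]stannane | CCCC[Sn](CCCC)(CCCC)C([Si](C)(C)C)=C=C([H])C | intermediate
13 | trans-fused 4-oxo-2-[(2S)-4-(trimethylsilyl)but-3-yn-2-yl] Weinreb amide | CC1=C[C@@H](C)[C@H]2[C@H](C(=O)N(C)OC)[C@H]([C@H](C)C#C[Si](C)(C)C)CC(=O)[C@@H]2C1 | intermediate
14 | potassium C3–C4 enolate of 13 | CC1=C[C@@H](C)[C@H]2[C@H](C(=O)N(C)OC)[C@H]([C@H](C)C#C[Si](C)(C)C)C=C([O-])[C@@H]2C1.[K+] | intermediate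
15 | C4 enol triflate | CC1=C[C@@H](C)[C@H]2[C@H](C(=O)N(C)OC)[C@H]([C@H](C)C#C[Si](C)(C)C)C=C(OS(=O)(=O)C(F)(F)F)[C@@H]2C1 | intermediate
16 | trans-fused N-methoxy-N,6,8-trimethyl-2-[(2S)-4-(trimethylsilyl)but-3-yn-2-yl]-1,2,4a,5,8,8a-hexahydronaphthalene-1-carboxamide | CC1=C[C@@H](C)[C@H]2[C@H](C(=O)N(C)OC)[C@H]([C@H](C)C#C[Si](C)(C)C)C=C[C@@H]2C1 | intermediate
17 | (S)-but-3-yn-2-ol | C[C@H](O)C#C | starting material
18 | (S)-4-iodobut-3-yn-2-ol | C[C@H](O)C#CI | intermediate
19 | (S,Z)-4-iodobut-3-en-2-ol | C[C@H](O)/C=C\I | intermediate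
20 | enyne alcohol, 2-[(2S,5Z,7S)-7-hydroxyoct-5-en-3-yn-2-yl] Weinreb amide | CC1=C[C@@H](C)[C@H]2[C@H](C(=O)N(C)OC)[C@H]([C@H](C)C#C/C=C\[C@H](C)O)C=C[C@@H]2C1 | intermediate
21 | dienol, 2-[(2R,3Z,5Z,7S)-7-hydroxyocta-3,5-dien-2-yl] Weinreb amide | CC1=C[C@@H](C)[C@H]2[C@H](C(=O)N(C)OC)[C@H]([C@H](C)/C=C\C=C/[C@H](C)O)C=C[C@@H]2C1 | intermediate
22 | tert-butyl 2-methyl-3-oxobutanoate | CC(=O)C(C)C(=O)OC(C)(C)C | starting material
23 | sodium lithium dianion of 22 | C=C([O-])C(C)=C([O-])OC(C)(C)C.[Na+].[Li+] | intermediate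
24 | seco tert-butyl 3,5-diketo ester (α-methyl epimers) | CC1=C[C@@H](C)[C@H]2[C@H](C(=O)CC(=O)C(C)C(=O)OC(C)(C)C)[C@H]([C@H](C)/C=C\C=C/[C@H](C)O)C=C[C@@H]2C1 | intermediate
25 | acylketene | CC1=C[C@@H](C)[C@H]2[C@H](C(=O)CC(=O)C(C)=C=O)[C@H]([C@H](C)/C=C\C=C/[C@H](C)O)C=C[C@@H]2C1 | intermediate
26 | chlorine-free macrolide (α-methyl epimers) | CC1=C[C@@H](C)[C@H]2[C@@H]3C(=O)CC(=O)C(C)C(=O)O[C@@H](C)/C=C\C=C/[C@@H](C)[C@@H]3C=C[C@@H]2C1 | intermediate
27 | monochloro macrolide | CC1=C[C@@H](C)[C@H]2[C@@H]3C(=O)C(Cl)C(=O)C(C)C(=O)O[C@@H](C)/C=C\C=C/[C@@H](C)[C@@H]3C=C[C@@H]2C1 | intermediate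
28 | chlorotonil A (CNP0300098.1) | CC1=C[C@@H](C)[C@H]2[C@@H]3C(=O)C(Cl)(Cl)C(=O)[C@H](C)C(=O)O[C@@H](C)/C=C\C=C/[C@@H](C)[C@@H]3C=C[C@@H]2C1 | target

**Step count**
Total: 17 steps. Longest linear sequence: 13 steps (1–5, 8–10, 13–17).

**Two steps most likely to fail**

Step 5 (thermodynamic inversion at C4a). The trans isomer carries a pseudoaxial 8-methyl, so the equilibrium may not lie far enough on the trans side. The fallback sets the trans relationship kinetically with an (E)-configured acyclic dienophile and closes ring B afterwards; it sets out from diene 3 and comes back at 9. 2-Methylfuran is opened oxidatively (NBS, NaHCO3, aqueous acetone, then pyridine) to (E)-4-oxopent-2-enal F1. An iminium-catalysed Diels–Alder reaction of F1 with 3 ((2R,5R)-5-benzyl-2-tert-butyl-3-methylimidazolidin-4-one trifluoroacetate, MeOH/H2O) gives 6-acetyl-2,4-dimethylcyclohex-3-ene-1-carbaldehyde F2, with the formyl group cis to the 2-methyl and trans to the acetyl. Wittig reaction of the aldehyde with Ph3P=CHOMe gives enol ether F3. C-Acylation of the enol ether with trichloroacetyl chloride and pyridine gives the β-methoxyvinyl trichloromethyl ketone F4. NaOMe in MeOH then cleaves the CCl3 group to the methyl ester and the methyl ketone enolate closes ring B by addition–elimination on the β-methoxyacrylate, giving the trans-fused methyl 6,8-dimethyl-4-oxo-1,4,4a,5,8,8a-hexahydronaphthalene-1-carboxylate F5. AlMe3/MeNHOMe·HCl converts F5 into 9.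

Step 16 (macrolactonisation; the enolised diketone can close onto the ketene to give a 4-hydroxy-2-pyrone instead). The fallback closes the macrocycle by C–C coupling after an intermolecular ester formation; it sets out from 16 and comes back at 26. Dianion 23 acylates 16 to give the silylalkyne tert-butyl diketo ester F6. Heating F6 with an excess of 19 in toluene (intermolecular capture of the acylketene) gives the (S,Z)-4-iodobut-3-en-2-yl ester F7. Intramolecular sila-Sonogashira coupling at high dilution (Pd(PPh3)4, CuI, CsF, DMF) gives the macrocyclic (Z)-enyne F8. Zn(Cu/Ag) reduction of F8 gives 26.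

**Further compounds**
F1 | step 5 | (E)-4-oxopent-2-enal | CC(=O)/C=C/C=O
F2 | step 5 | 6-acetyl-2,4-dimethylcyclohex-3-ene-1-carbaldehyde (CHO cis to 2-Me, trans to acetyl) | CC1=C[C@@H](C)[C@@H](C=O)[C@H](C(C)=O)C1
F3 | step 5 | 1-[6-(2-methoxyvinyl)-3,5-dimethylcyclohex-3-en-1-yl]ethanone | CC1=C[C@@H](C)[C@@H](C=COC)[C@H](C(C)=O)C1
F4 | step 5 | β-methoxyvinyl trichloromethyl ketone | CC1=C[C@@H](C)[C@@H](C(=COC)C(=O)C(Cl)(Cl)Cl)[C@H](C(C)=O)C1
F5 | step 5 | trans-fused methyl 6,8-dimethyl-4-oxo-1,4,4a,5,8,8a-hexahydronaphthalene-1-carboxylate | CC1=C[C@@H](C)[C@H]2[C@H](C(=O)OC)C=CC(=O)[C@@H]2C1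
F6 | step 16 | silylalkyne tert-butyl diketo ester | CC1=C[C@@H](C)[C@H]2[C@H](C(=O)CC(=O)C(C)C(=O)OC(C)(C)C)[C@H]([C@H](C)C#C[Si](C)(C)C)C=C[C@@H]2C1
F7 | step 16 | (S,Z)-4-iodobut-3-en-2-yl diketo ester | CC1=C[C@@H](C)[C@H]2[C@H](C(=O)CC(=O)C(C)C(=O)O[C@@H](C)/C=C\I)[C@H]([C@H](C)C#C[Si](C)(C)C)C=C[C@@H]2C1
F8 | step 16 | macrocyclic (Z)-enyne | CC1=C[C@@H](C)[C@H]2[C@@H]3C(=O)CC(=O)C(C)C(=O)O[C@@H](C)/C=C\C#C[C@@H](C)[C@@H]3C=C[C@@H]2C1
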